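## Retrosynthetic overview

1. The two peri phenolic C–O bonds (C5–O and C5''–O) are made last, by a twofold chromone-carbonyl-directed C–H oxygenation of a 5,5''-dideoxy biflavone. This avoids the 6- versus 8-aryl ambiguity of phloroglucinol-derived flavones and keeps the biaryl coupling only di-ortho-substituted.
2. The dideoxy biflavone is cut at the C3'–C6'' biaryl bond: one-pot Miyaura borylation/Suzuki–Miyaura coupling of a 3'-bromoflavone (unit 1) with a 6-bromo-7-hydroxyflavone (unit 2).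
3. Each bromoflavone comes in one operation (aldol, oxa-Michael, dehydrogenation) from a 2-hydroxyacetophenone and a benzaldehyde; four commercial building blocks in all.
4. Ring order: pyranone ring C of unit 1 and pyranone ring C of unit 2 (independently), then the biaryl union, then the two C–O bonds.

Assumption: the SMILES has no stereodescriptor and the molecule has no stereocentre (the biaryl axis is not configurationally defined), so no stereocontrol is needed; bromoketone 6 is taken as a catalogue compound.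

## Route

Step 1
Reactants: 1 1-(2-hydroxy-4-methoxyphenyl)ethan-1-one (paeonol); 2 3-bromo-4-methoxybenzaldehyde
Product: 5 2-(3-bromo-4-methoxyphenyl)-7-methoxy-4H-chromen-4-one, via chalcone 3 (not isolated), via flavanone 4 (not isolated)
Conditions: pyrrolidine (0.5 equiv), I2 (10 mol%), DMSO, 150 °C, 8 h
Reagents that add atoms: none
Why: Pyrrolidine-mediated Claisen–Schmidt aldol condensation gives chalcone 3, its 2'-OH closes by oxa-Michael addition to racemic flavanone 4, and catalytic I2 with DMSO as terminal oxidant dehydrogenates it to the flavone (aldol/oxa-Michael/I2–DMSO dehydrogenation domino, which erases the flavanone stereocentre); the aryl bromide and methyl ethers are inert.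

Step 2
Reactants: 6 1-(5-bromo-2,4-dihydroxyphenyl)ethan-1-one; 7 4-methoxybenzaldehyde
Product: 10 6-bromo-7-hydroxy-2-(4-methoxyphenyl)-4H-chromen-4-one, via chalcone 8 (not isolated), via flavanone 9 (not isolated)
Conditions: pyrrolidine (1.2 equiv), I2 (10 mol%), DMSO, 150 °C, 10 h; then dilute HCl, aq Na2S2O3
Reagents that add atoms: none
Why: The same aldol/oxa-Michael/I2–DMSO dehydrogenation domino applies, and because only one hydroxyl is ortho to the acyl group the ring closure is regiochemically unambiguous, putting Br at C6 and the free OH at C7; the acidic 4-OH is carried as its pyrrolidinium phenoxide, hence the extra pyrrolidine.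

Step 3
Reactants: 5 2-(3-bromo-4-methoxyphenyl)-7-methoxy-4H-chromen-4-one (1.1 equiv); 10 6-bromo-7-hydroxy-2-(4-methoxyphenyl)-4H-chromen-4-one
Product: 12 7-hydroxy-6-[2-methoxy-5-(7-methoxy-4-oxo-4H-chromen-2-yl)phenyl]-2-(4-methoxyphenyl)-4H-chromen-4-one, via pinacol boronate 11 (not isolated)
Conditions: 5, B2pin2 (1.15 equiv), Pd2(dba)3 (2 mol%), XPhos (8 mol%), KOAc, 1,4-dioxane, 100 °C, 3 h; then 10, 3 M aq K3PO4, 100 °C, 12 h; dilute HCl work-up
Reagents that add atoms: none
Why: Miyaura borylation of bromide 5 gives boronate 11, which undergoes Suzuki–Miyaura cross-coupling with bromide 10 once aqueous K3PO4 is added; the new biaryl bond carries only two ortho substituents, and XPhos-ligated zerovalent palladium tolerates the phenoxide of 10.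

Step 4
Reactants: 12 7-hydroxy-6-[2-methoxy-5-(7-methoxy-4-oxo-4H-chromen-2-yl)phenyl]-2-(4-methoxyphenyl)-4H-chromen-4-one
Product: 14 5,7-dihydroxy-6-[5-(5-hydroxy-7-methoxy-4-oxo-4H-chromen-2-yl)-2-methoxyphenyl]-2-(4-methoxyphenyl)-4H-chromen-4-one (the target), via tris(trifluoroacetate) 13 (not isolated)
Conditions: TFA/TFAA (3:1), 25 °C, 30 min; then [RuCl2(p-cymene)]2 (10 mol%), PhI(OCOCF3)2 (4.0 equiv), 80 °C, 12 h; then aq NaHCO3, THF, 25 °C
Reagents that add atoms: [bis(trifluoroacetoxy)iodo]benzene, O=C(OI(OC(=O)C(F)(F)F)c1ccccc1)C(F)(F)F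
Why: Proposed new method: a twofold chromone-carbonyl-directed peri-C–H trifluoroacetoxylation of an unsymmetrical biflavone with in-situ O-trifluoroacetyl masking of the free phenol; TFAA first turns the 7''-OH into an electron-poor trifluoroacetate that resists the hypervalent iodine oxidant, the cationic divalent ruthenium carboxylate binds each C4=O and cleaves the only C–H bond that can give a five-membered ruthenacycle (C5–H and C5''–H) by carboxylate-assisted metalation, PhI(OCOCF3)2 oxidises each ruthenacycle to tetravalent ruthenium, and C–O reductive elimination gives the aryl trifluoroacetates of 13, which the bicarbonate work-up hydrolyses together with the 7''-ester; C5''–H should remain reachable because the 6''-aryl ring lies twisted out of plane and can turn its unsubstituted ortho side toward it, and no 6/8 regioisomers can arise because each carbonyl reaches only its peri position; closest known reaction type: ruthenium-catalysed ketone-directed ortho-C–H hydroxylation of aryl ketones and simple monomeric flavones with hypervalent iodine oxidants in TFA/TFAA, not shown twofold on a biflavone, at a peri C–H flanked by an aryl group, or with a free phenol present.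

## Compound list

1 | 1-(2-hydroxy-4-methoxyphenyl)ethan-1-one (paeonol) | CC(=O)c1ccc(OC)cc1O | starting material
2 | 3-bromo-4-methoxybenzaldehyde | COc1ccc(C=O)cc1Br | starting material
3 | (E)-3-(3-bromo-4-methoxyphenyl)-1-(2-hydroxy-4-methoxyphenyl)prop-2-en-1-one (chalcone) | COc1ccc(C(=O)/C=C/c2ccc(OC)c(Br)c2)c(O)c1 | intermediate
4 | racemic 2-(3-bromo-4-methoxyphenyl)-7-methoxychroman-4-one (flavanone) | COc1ccc2c(c1)OC(c1ccc(OC)c(Br)c1)CC2=O | intermediate
5 | 2-(3-bromo-4-methoxyphenyl)-7-methoxy-4H-chromen-4-one | COc1ccc2c(c1)oc(-c1ccc(OC)c(Br)c1)cc2=O | intermediate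
6 | 1-(5-bromo-2,4-dihydroxyphenyl)ethan-1-one | CC(=O)c1cc(Br)c(O)cc1O | starting material
7 | 4-methoxybenzaldehyde | COc1ccc(C=O)cc1 | starting material
8 | (E)-1-(5-bromo-2,4-dihydroxyphenyl)-3-(4-methoxyphenyl)prop-2-en-1-one (chalcone) | COc1ccc(/C=C/C(=O)c2cc(Br)c(O)cc2O)cc1 | intermediate
9 | racemic 6-bromo-7-hydroxy-2-(4-methoxyphenyl)chroman-4-one (flavanone) | COc1ccc(C2CC(=O)c3cc(Br)c(O)cc3O2)cc1 | intermediate
10 | 6-bromo-7-hydroxy-2-(4-methoxyphenyl)-4H-chromen-4-one | COc1ccc(-c2cc(=O)c3cc(Br)c(O)cc3o2)cc1 | intermediate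
11 | 7-methoxy-2-[4-methoxy-3-(4,4,5,5-tetramethyl-1,3,2-dioxaborolan-2-yl)phenyl]-4H-chromen-4-one (pinacol boronate) | COc1ccc2c(c1)oc(-c1ccc(OC)c(B3OC(C)(C)C(C)(C)O3)c1)cc2=O | intermediate
12 | 7-hydroxy-6-[2-methoxy-5-(7-methoxy-4-oxo-4H-chromen-2-yl)phenyl]-2-(4-methoxyphenyl)-4H-chromen-4-one | COc1ccc(-c2cc(=O)c3cc(-c4cc(-c5cc(=O)c6ccc(OC)cc6o5)ccc4OC)c(O)cc3o2)cc1 | intermediate
13 | 6-[2-methoxy-5-(7-methoxy-4-oxo-5-(trifluoroacetoxy)-4H-chromen-2-yl)phenyl]-2-(4-methoxyphenyl)-4-oxo-4H-chromene-5,7-diyl bis(trifluoroacetate) | COc1ccc(-c2cc(=O)c3c(OC(=O)C(F)(F)F)c(-c4cc(-c5cc(=O)c6c(OC(=O)C(F)(F)F)cc(OC)cc6o5)ccc4OC)c(OC(=O)C(F)(F)F)cc3o2)cc1 | intermediate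
14 | 5,7-dihydroxy-6-[5-(5-hydroxy-7-methoxy-4-oxo-4H-chromen-2-yl)-2-methoxyphenyl]-2-(4-methoxyphenyl)-4H-chromen-4-one (CNP0281098.0) | COc1ccc(-c2cc(=O)c3c(O)c(-c4cc(-c5cc(=O)c6c(O)cc(OC)cc6o5)ccc4OC)c(O)cc3o2)cc1 | target

## Step count

Total steps: 4. Longest linear sequence: 3 (step 1 or step 2, then step 3, then step 4).

## Steps most likely to fail

**Step 4 (the proposed new twofold C–H oxygenation).** The C5''–H bond next to the 6''-aryl group may not metalate, which would stop the reaction at the mono-hydroxylated compound, and the oxidant may attack the anisole rings. The fallback uses known chemistry only and carries both peri oxygens from the start; it sets out from 2 and comes back at 14. Claisen–Schmidt condensation of 2 with commercial 1-(2-hydroxy-4,6-dimethoxyphenyl)ethan-1-one (KOH, EtOH, 25 °C) gives (E)-3-(3-bromo-4-methoxyphenyl)-1-(2-hydroxy-4,6-dimethoxyphenyl)prop-2-en-1-one F1. Oxidative cyclisation (I2 10 mol%, DMSO, 130 °C) gives 2-(3-bromo-4-methoxyphenyl)-5,7-dimethoxy-4H-chromen-4-one F2. Miyaura borylation (B2pin2, PdCl2(dppf), KOAc, dioxane, 90 °C) gives 5,7-dimethoxy-2-[4-methoxy-3-(4,4,5,5-tetramethyl-1,3,2-dioxaborolan-2-yl)phenyl]-4H-chromen-4-one F3. In parallel, commercial acacetin (5,7-dihydroxy-2-(4-methoxyphenyl)-4H-chromen-4-one) is benzylated at the non-chelated 7-OH (benzyl bromide, K2CO3, acetone, reflux) to 7-(benzyloxy)-5-hydroxy-2-(4-methoxyphenyl)-4H-chromen-4-one F4. Iodination ortho to the free 5-OH (benzyltrimethylammonium dichloroiodate, CaCO3, CH2Cl2/MeOH, 25 °C) gives 7-(benzyloxy)-5-hydroxy-6-iodo-2-(4-methoxyphenyl)-4H-chromen-4-one F5. Suzuki–Miyaura coupling of F3 with F5 (Pd(OAc)2, SPhos, K3PO4, toluene/H2O, 100 °C) gives 7-(benzyloxy)-6-[5-(5,7-dimethoxy-4-oxo-4H-chromen-2-yl)-2-methoxyphenyl]-5-hydroxy-2-(4-methoxyphenyl)-4H-chromen-4-one F6. BCl3 (CH2Cl2, −78 to 0 °C) then removes the benzyl ether and, by chelation to the C4 carbonyl, only the 5-O-methyl group, giving 14.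

**Step 3 (one-pot borylation/Suzuki coupling of two sparingly soluble flavones).** Boronate 11 may protodeboronate, and the phenoxide of 10 may couple slowly. The fallback avoids borylating a flavone and builds the pyranone ring of unit 1 after the biaryl bond; it sets out from 10 and comes back at 12. Suzuki–Miyaura coupling of 10 with commercial (5-formyl-2-methoxyphenyl)boronic acid (Pd(OAc)2, SPhos, K3PO4, dioxane/H2O, 90 °C) gives 3-[7-hydroxy-2-(4-methoxyphenyl)-4-oxo-4H-chromen-6-yl]-4-methoxybenzaldehyde F7. Claisen–Schmidt condensation of F7 with 1 (KOH, EtOH, 25 °C) gives (E)-3-[3-[7-hydroxy-2-(4-methoxyphenyl)-4-oxo-4H-chromen-6-yl]-4-methoxyphenyl]-1-(2-hydroxy-4-methoxyphenyl)prop-2-en-1-one F8. Oxidative cyclisation of F8 (I2 10 mol%, DMSO, 130 °C) gives 12.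

**Step 2 (domino annulation with a free, acidic phenol).** The phenoxide may slow the aldol stage, and the activated ring may be iodinated. The fallback replaces the aldol/oxidation logic by C-acylation and cyclodehydration; it sets out from 6 and comes back at 10. The lithium polyanion of 6 (LiN(SiMe3)2, 4.2 equiv, THF, −78 °C) is C-acylated with 4-methoxybenzoyl chloride (1.0 equiv, −78 to 25 °C, then dilute HCl) to give 1-(5-bromo-2,4-dihydroxyphenyl)-3-(4-methoxyphenyl)propane-1,3-dione F9. Cyclodehydration of F9 (catalytic H2SO4, AcOH, 100 °C) gives 10.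

## Further compounds

F1 | step 4 | (E)-3-(3-bromo-4-methoxyphenyl)-1-(2-hydroxy-4,6-dimethoxyphenyl)prop-2-en-1-one | COc1cc(O)c(C(=O)/C=C/c2ccc(OC)c(Br)c2)c(OC)c1
F2 | step 4 | 2-(3-bromo-4-methoxyphenyl)-5,7-dimethoxy-4H-chromen-4-one | COc1cc(OC)c2c(c1)oc(-c1ccc(OC)c(Br)c1)cc2=O
F3 | step 4 | 5,7-dimethoxy-2-[4-methoxy-3-(4,4,5,5-tetramethyl-1,3,2-dioxaborolan-2-yl)phenyl]-4H-chromen-4-one | COc1cc(OC)c2c(c1)oc(-c1ccc(OC)c(B3OC(C)(C)C(C)(C)O3)c1)cc2=O
F4 | step 4 | 7-(benzyloxy)-5-hydroxy-2-(4-methoxyphenyl)-4H-chromen-4-one | COc1ccc(-c2cc(=O)c3c(O)cc(OCc4ccccc4)cc3o2)cc1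
F5 | step 4 | 7-(benzyloxy)-5-hydroxy-6-iodo-2-(4-methoxyphenyl)-4H-chromen-4-one | COc1ccc(-c2cc(=O)c3c(O)c(I)c(OCc4ccccc4)cc3o2)cc1
F6 | step 4 | 7-(benzyloxy)-6-[5-(5,7-dimethoxy-4-oxo-4H-chromen-2-yl)-2-methoxyphenyl]-5-hydroxy-2-(4-methoxyphenyl)-4H-chromen-4-one | COc1ccc(-c2cc(=O)c3c(O)c(-c4cc(-c5cc(=O)c6c(OC)cc(OC)cc6o5)ccc4OC)c(OCc7ccccc7)cc3o2)cc1
F7 | step 3 | 3-[7-hydroxy-2-(4-methoxyphenyl)-4-oxo-4H-chromen-6-yl]-4-methoxybenzaldehyde | COc1ccc(-c2cc(=O)c3cc(-c4cc(C=O)ccc4OC)c(O)cc3o2)cc1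
F8 | step 3 | (E)-3-[3-[7-hydroxy-2-(4-methoxyphenyl)-4-oxo-4H-chromen-6-yl]-4-methoxyphenyl]-1-(2-hydroxy-4-methoxyphenyl)prop-2-en-1-one | COc1ccc(-c2cc(=O)c3cc(-c4cc(/C=C/C(=O)c5ccc(OC)cc5O)ccc4OC)c(O)cc3o2)cc1
F9 | step 2 | 1-(5-bromo-2,4-dihydroxyphenyl)-3-(4-methoxyphenyl)propane-1,3-dione | COc1ccc(C(=O)CC(=O)c2cc(Br)c(O)cc2O)cc1
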